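**Strategy.** The molecule is cut at the biaryl bond between C6' of ring B of the (2R)-eriodictyol half and C8 of ring A of the luteolin half. Both atoms are C–H carbons, so the key step is an anodic dehydrogenative phenol–arene cross-coupling. The flavanone precursor carries a single free phenol (3'-OH), to which C6' is para, and perbenzylated luteolin offers C8, its most nucleophilic C–H between the 7-oxygen and O1. One electrolysis thus joins two complete flavonoid units without halogen or boron handles. Ring A of the flavanone is silenced as a bis(benzyl carbonate); its C2 stereocenter comes from a rhodium-catalysed asymmetric 1,4-addition to a chromone, and hydrogenolysis finishes.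

Key step: step 5

**Remarks**
- The target is the (2R)-flavanone; the C6'–C8 axis carries three ortho substituents but is not specified, so no atroposelection is attempted.
- Assumption: 2-(benzyloxy)-5-bromophenol (3) is taken as a catalogue compound.

**Step 1**
Reactants: 1 5,7-dihydroxychromone
Product: 2 5,7-bis[(benzyloxycarbonyl)oxy]-4H-chromen-4-one
Conditions: CbzCl (2.6 equiv), Et3N, DMAP (cat.), THF, 0 °C to rt
Reagents that add atoms: benzyl chloroformate, O=C(Cl)OCc1ccccc1
Why: DMAP-catalysed O-acylation should convert both phenols (the hydrogen-bonded 5-OH included) into aryl benzyl carbonates, which deactivate ring A toward oxidation and electrophiles and are later removed by hydrogenolysis.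

**Step 2**
Reactants: 3 2-(benzyloxy)-5-bromophenol
Product: 6 [4-(benzyloxy)-3-hydroxyphenyl]boronic acid, via dilithio phenolate 4 (not isolated), via lithium triisopropoxyborate 5 (not isolated)
Conditions: n-BuLi (2.2 equiv), THF, −78 °C; B(Oi-Pr)3, −78 °C to rt; aq. HCl
Reagents that add atoms: triisopropyl borate, CC(C)OB(OC(C)C)OC(C)C; water, O
Why: Deprotonation of the phenol followed by bromine–lithium exchange gives an aryllithium that is trapped by the borate and hydrolysed to the boronic acid (lithiation–borylation).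

**Step 3**
Reactants: 2 5,7-bis[(benzyloxycarbonyl)oxy]-4H-chromen-4-one; 6 [4-(benzyloxy)-3-hydroxyphenyl]boronic acid
Product: 7 (2R)-2-[4-(benzyloxy)-3-hydroxyphenyl]-5,7-bis[(benzyloxycarbonyl)oxy]chroman-4-one
Conditions: 6 (2 equiv), [Rh(OH)(cod)]2 (cat.), (R)-MeO-F12-BIPHEP (cat.), toluene/H2O, 35 °C
Reagents that add atoms: none
Why: Hayashi–Miyaura rhodium-catalysed asymmetric 1,4-addition to the C2=C3 enone of the chromone should set C2 under catalyst control, the (R)-configured electron-poor bisphosphine (2,2'-bis[bis(3,4,5-trifluorophenyl)phosphino]-6,6'-dimethoxybiphenyl) delivering the aryl to the face that corresponds to (2R) by analogy with the (R)-BINAP to (R)-3-arylcyclohexanone correlation, while the base-free aqueous medium avoids retro-oxa-Michael racemisation and spares the carbonates.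

**Step 4**
Reactants: 8 luteolin
Product: 9 5,7-bis(benzyloxy)-2-[3,4-bis(benzyloxy)phenyl]-4H-chromen-4-one
Conditions: BnBr (6 equiv), K2CO3, DMF, 80 °C
Reagents that add atoms: benzyl bromide, BrCc1ccccc1
Why: Williamson etherification under forcing conditions should alkylate all four phenols, including the chelated 5-OH, so that ring A is an electron-rich dialkoxyarene with C8 as its preferred site of substitution.

**Step 5**
Reactants: 7 (2R)-2-[4-(benzyloxy)-3-hydroxyphenyl]-5,7-bis[(benzyloxycarbonyl)oxy]chroman-4-one; 9 5,7-bis(benzyloxy)-2-[3,4-bis(benzyloxy)phenyl]-4H-chromen-4-one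
Product: 10 (2R)-2-{4-(benzyloxy)-2-[5,7-bis(benzyloxy)-2-(3,4-bis(benzyloxy)phenyl)-4-oxo-4H-chromen-8-yl]-5-hydroxyphenyl}-5,7-bis[(benzyloxycarbonyl)oxy]chroman-4-one
Conditions: 9 (3 equiv), boron-doped diamond anode, Ni cathode, undivided cell, Bu3MeN+ MeOSO3− (0.09 M), HFIP, 50 °C, constant current, 2.0 F per mol of 7
Reagents that add atoms: none
Why: At the anode in HFIP the only free phenol, the 3'-OH on ring B of 7, is oxidised to a hydrogen-bond-stabilised phenoxyl radical with spin and charge at C2', C4' and C6'; C8 of ring A of 9 attacks the unhindered para carbon C6', and a second electron transfer with loss of two protons rearomatises both rings while HFIP is reduced to H2 at the cathode. The closest known reaction type is the anodic dehydrogenative phenol–arene cross-coupling of guaiacol-type phenols with alkoxyarenes in HFIP, together with para-selective oxidative phenol–arene couplings by trivalent iodine reagents. No ring is closed and no stereocenter is formed; the biaryl axis is left uncontrolled, and C2 is not endangered because the oxidised 3'-oxygen is meta to C1', so no quinone methide through C2–H can form. Chemoselectivity rests on the carbonates, which raise the oxidation potential and lower the nucleophilicity of ring A of 7, and on the threefold excess of 9, so that cross-coupling should outrun self-coupling. Site selectivity on 7 follows from C2' being flanked by the 3'-oxygen and the chromanone, and on 9 from C8 being the established site of electrophilic substitution in 5,7-dialkoxyflavones (C6 lies between two benzyloxy groups and ring B of 9 is deactivated by conjugation with the pyranone).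

**Step 6**
Reactants: 10 (2R)-2-{4-(benzyloxy)-2-[5,7-bis(benzyloxy)-2-(3,4-bis(benzyloxy)phenyl)-4-oxo-4H-chromen-8-yl]-5-hydroxyphenyl}-5,7-bis[(benzyloxycarbonyl)oxy]chroman-4-one
Product: 11 (2R)-2-{2-[2-(3,4-dihydroxyphenyl)-5,7-dihydroxy-4-oxo-4H-chromen-8-yl]-4,5-dihydroxyphenyl}-5,7-dihydroxychroman-4-one (CNP0228504.1)
Conditions: H2 (1 atm), Pd/C (10 %), THF/MeOH, rt
Reagents that add atoms: none
Why: Hydrogenolysis should cleave the five benzyl ethers and the two benzyl carbonates (the latter with loss of CO2) under neutral conditions that leave the C2 stereocenter, the flavanone ketone and the flavone enone intact when the reaction is stopped at full debenzylation.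

**Compound list**
1 | 5,7-dihydroxy-4H-chromen-4-one (5,7-dihydroxychromone) | O=c1ccoc2cc(O)cc(O)c12 | starting material
2 | 5,7-bis[(benzyloxycarbonyl)oxy]-4H-chromen-4-one | O=c1ccoc2cc(OC(=O)OCc3ccccc3)cc(OC(=O)OCc3ccccc3)c12 | intermediate
3 | 2-(benzyloxy)-5-bromophenol | Oc1cc(Br)ccc1OCc1ccccc1 | starting material
4 | lithium 2-(benzyloxy)-5-lithiophenolate | [Li]Oc1cc([Li])ccc1OCc1ccccc1 | intermediate
5 | dilithium [4-(benzyloxy)-3-oxidophenyl]tri(propan-2-yloxy)borate | [Li+].[Li+].[O-]c1cc([B-](OC(C)C)(OC(C)C)OC(C)C)ccc1OCc1ccccc1 | intermediate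
6 | [4-(benzyloxy)-3-hydroxyphenyl]boronic acid | OB(O)c1ccc(OCc2ccccc2)c(O)c1 | intermediate
7 | (2R)-2-[4-(benzyloxy)-3-hydroxyphenyl]-5,7-bis[(benzyloxycarbonyl)oxy]chroman-4-one | O=C1C[C@H](c2ccc(OCc3ccccc3)c(O)c2)Oc2cc(OC(=O)OCc3ccccc3)cc(OC(=O)OCc3ccccc3)c21 | intermediate
8 | luteolin (5,7,3',4'-tetrahydroxyflavone) | O=c1cc(-c2ccc(O)c(O)c2)oc2cc(O)cc(O)c12 | starting material
9 | 5,7-bis(benzyloxy)-2-[3,4-bis(benzyloxy)phenyl]-4H-chromen-4-one (tetra-O-benzylluteolin) | O=c1cc(-c2ccc(OCc3ccccc3)c(OCc3ccccc3)c2)oc2cc(OCc3ccccc3)cc(OCc3ccccc3)c12 | intermediate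
10 | (2R)-flavanone bis(benzyl carbonate) with 3'-OH, 4'-OBn and the tetra-O-benzylluteolin-8-yl group at C6' | O=C1C[C@H](c2cc(O)c(OCc3ccccc3)cc2-c2c(OCc3ccccc3)cc(OCc3ccccc3)c3c(=O)cc(-c4ccc(OCc5ccccc5)c(OCc5ccccc5)c4)oc23)Oc2cc(OC(=O)OCc3ccccc3)cc(OC(=O)OCc3ccccc3)c21 | intermediate
11 | (2R)-eriodictyol-(6'→8)-luteolin, CNP0228504.1 | O=C1C[C@H](c2cc(O)c(O)cc2-c2c(O)cc(O)c3c(=O)cc(-c4ccc(O)c(O)c4)oc23)Oc2cc(O)cc(O)c21 | target

**Totals.** 6 steps; longest linear sequence 4 steps (steps 2, 3, 5, 6 or 1, 3, 5, 6).

**Steps most likely to fail**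

Step 5. The electrolysis may be diverted by self-coupling or C–O coupling of the phenol, by attack at C6 of 9, or by over-oxidation of the product phenol. The hydrogen-bonded flavone may also be too weak a nucleophile in HFIP. The fallback is a Suzuki–Miyaura coupling and sets out from 7 and 9. Flavanone 7 is brominated para to its free phenol (NBS, MeCN, 0 °C; ring A is inert as the bis-carbonate) to give (2R)-2-[4-(benzyloxy)-2-bromo-5-hydroxyphenyl]-5,7-bis[(benzyloxycarbonyl)oxy]chroman-4-one F1. Flavone 9 is iodinated at C8 (NIS, CF3CO2H, CH2Cl2) to give 5,7-bis(benzyloxy)-2-[3,4-bis(benzyloxy)phenyl]-8-iodo-4H-chromen-4-one F2. Miyaura borylation (B2pin2, PdCl2(dppf), KOAc, dioxane, 85 °C) converts it into 5,7-bis(benzyloxy)-2-[3,4-bis(benzyloxy)phenyl]-8-(4,4,5,5-tetramethyl-1,3,2-dioxaborolan-2-yl)-4H-chromen-4-one F3. Coupling of F1 with F3 (Pd(OAc)2, SPhos, K3PO4, toluene/H2O, 50 °C, short reaction time to spare C2 and the carbonates) comes back to the route at 10.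

Step 3. Protodeboronation of the electron-rich boronic acid may outrun transmetalation, facial selectivity may be insufficient next to the 5-acyloxy group, or the sense of induction may not transfer. The fallback sets out from 2 and 6. Ligand-free [Rh(OH)(cod)]2 in dioxane/H2O, a more active diene–rhodium catalyst, should give racemic 2-[4-(benzyloxy)-3-hydroxyphenyl]-5,7-bis[(benzyloxycarbonyl)oxy]chroman-4-one F4. A kinetic resolution by Noyori-type asymmetric transfer hydrogenation follows (RhCl(Cp*)[(S,S)-TsDPEN], HCO2H/Et3N, EtOAc, rt, halted near half conversion). It should reduce the (2S)-enantiomer to the cis-alcohol (2S,4S)-2-[4-(benzyloxy)-3-hydroxyphenyl]-5,7-bis[(benzyloxycarbonyl)oxy]chroman-4-ol F5 and leave the (2R)-ketone, which is 7, where the route is rejoined.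

Step 6. Hydrogenation may run on to the C2=C3 bond of the flavone or open the benzylic C2–O1 bond of the flavanone, or it may stall before all seven groups are gone. The fallback sets out from 10 and replaces reductive cleavage by cation-scavenged Lewis-acid cleavage (BCl3, pentamethylbenzene, CH2Cl2, −78 °C, then MeOH). The benzyl groups are transferred to the scavenger and the carbonates lose CO2. It arrives directly at 11 and makes no new compound (F0).

**Further compounds**
F1 | step 5 | (2R)-2-[4-(benzyloxy)-2-bromo-5-hydroxyphenyl]-5,7-bis[(benzyloxycarbonyl)oxy]chroman-4-one | O=C1C[C@H](c2cc(O)c(OCc3ccccc3)cc2Br)Oc2cc(OC(=O)OCc3ccccc3)cc(OC(=O)OCc3ccccc3)c21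
F2 | step 5 | 5,7-bis(benzyloxy)-2-[3,4-bis(benzyloxy)phenyl]-8-iodo-4H-chromen-4-one | O=c1cc(-c2ccc(OCc3ccccc3)c(OCc3ccccc3)c2)oc2c(I)c(OCc3ccccc3)cc(OCc3ccccc3)c12
F3 | step 5 | 5,7-bis(benzyloxy)-2-[3,4-bis(benzyloxy)phenyl]-8-(4,4,5,5-tetramethyl-1,3,2-dioxaborolan-2-yl)-4H-chromen-4-one | O=c1cc(-c2ccc(OCc3ccccc3)c(OCc3ccccc3)c2)oc2c(B3OC(C)(C)C(C)(C)O3)c(OCc3ccccc3)cc(OCc3ccccc3)c12
F4 | step 3 | racemic 2-[4-(benzyloxy)-3-hydroxyphenyl]-5,7-bis[(benzyloxycarbonyl)oxy]chroman-4-one | O=C1CC(c2ccc(OCc3ccccc3)c(O)c2)Oc2cc(OC(=O)OCc3ccccc3)cc(OC(=O)OCc3ccccc3)c21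
F5 | step 3 | (2S,4S)-2-[4-(benzyloxy)-3-hydroxyphenyl]-5,7-bis[(benzyloxycarbonyl)oxy]chroman-4-ol | O[C@H]1C[C@@H](c2ccc(OCc3ccccc3)c(O)c2)Oc2cc(OC(=O)OCc3ccccc3)cc(OC(=O)OCc3ccccc3)c21
F0 | step 6 | none | none
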